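**Plan**

- Numbering: C1 (methyl-bearing ring-fusion carbon), C2 (OAc), C3, C4 (isopropyl carbinol), C5 (ring-fusion CH), C6 (aroyloxy), C7, C8 (methyl-bearing olefin carbon), C9, C10. Ring A = C1–C5, ring B = C5–C10 plus C1; β is the face of the C1 methyl.
- Retrosynthesis: the C2–O acetate and C6–O aroyl bonds are cut first, then C7–C8 of ring B. C7 is the single methylene between the oxygenated C6 and the C8=C9 olefin, so with C6 as a ketone this bond joins a methyl-ketone enolate carbon to an alkenyl halide carbon. Further cuts are C4–isopropyl, C1–C10 and C5–C6.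
- Forward: ring A comes ready-made as an (R)-4-silyloxy-2-methylcyclopentenone. C5–C6 (isopropenyl copper reagent) and C1–C10 ((Z)-3-iodobut-2-enyl bromide) are attached, C4 becomes the isopropyl carbinol, the isopropenyl group is cleaved to the acetyl group, and ring B is closed last at C7–C8 by palladium.
- Stereochemistry: the C4 silyloxy group of the enone sends the isopropenyl group to the opposite face (C5). The C5 group then directs the alkylation (C1, hence the trans fusion) and the isopropyl addition (C4). The C4 hydroxyl finally delivers hydride to C6 and to C2.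

Key step: step 13

Remark: the alkenyl halide is carried as the iodide with iodine cis to C10 (Z), made geometrically pure from but-2-yn-1-ol; only this geometry can give the cis olefin of ring B, and the iodide undergoes oxidative addition under the mildest conditions.

**Route**

Step 1
Reactants: 1 but-2-yn-1-ol
Product: 3 (Z)-3-iodobut-2-en-1-ol, via cyclic alkenylalanate 2 (not isolated)
Conditions: NaAlH2(OCH2CH2OMe)2, THF, 0 °C to rt; then I2, THF, −78 °C
Reagents that add atoms: iodine, II
Why: Alkoxide-directed trans-hydroalumination of the propargylic alcohol places aluminium on C3 in a five-membered alanate, and iodinolysis with retention puts iodine cis to the CH2OH group (hydroalumination–iodination).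

Step 2
Reactants: 3 (Z)-3-iodobut-2-en-1-ol
Product: 4 (Z)-1-bromo-3-iodobut-2-ene
Conditions: CBr4, PPh3, CH2Cl2, 0 °C
Reagents that add atoms: tetrabromomethane, BrC(Br)(Br)Br
Why: Appel bromination of a primary allylic alcohol runs under neutral conditions and does not touch the alkenyl iodide or its geometry.

Step 3
Reactants: 5 (R)-4-(tert-butyldimethylsilyloxy)cyclopent-2-en-1-one
Product: 6 (R)-4-(tert-butyldimethylsilyloxy)-2-iodocyclopent-2-en-1-one
Conditions: I2, pyridine, CH2Cl2, 0 °C to rt
Reagents that add atoms: iodine, II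
Why: Pyridine-mediated α-iodination of the enone (conjugate addition, iodination of the enolate, elimination) is routine for 4-silyloxycyclopentenones and leaves the C4 stereocentre untouched.

Step 4
Reactants: 6 (R)-4-(tert-butyldimethylsilyloxy)-2-iodocyclopent-2-en-1-one
Product: 7 (R)-4-(tert-butyldimethylsilyloxy)-2-methylcyclopent-2-en-1-one
Conditions: SnMe4, Pd2(dba)3 (cat.), AsPh3, CuI (cat.), NMP, 60 °C
Reagents that add atoms: tetramethylstannane, C[Sn](C)(C)C
Why: Stille coupling of the α-iodoenone transfers a methyl group under neutral conditions, so the β-silyloxy group is not eliminated.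

Step 5
Reactants: 7 (R)-4-(tert-butyldimethylsilyloxy)-2-methylcyclopent-2-en-1-one; 8 isopropenylmagnesium bromide
Product: 9 2-(trimethylsilyloxy)-1-methyl-5β-isopropenyl-4α-(tert-butyldimethylsilyloxy)cyclopent-1-ene
Conditions: CuBr·SMe2 (10 mol%), Me3SiCl, HMPA, THF, −78 °C; Et3N quench
Reagents that add atoms: chlorotrimethylsilane, C[Si](C)(C)Cl
Why: Copper-catalysed conjugate addition with in situ O-silylation occurs on the face opposite to the C4 silyloxy group, which sets C5 (isopropenyl β, H α) and fixes the enolate regiochemistry as the silyl enol ether.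

Step 6
Reactants: 9 silyl enol ether; 4 (Z)-1-bromo-3-iodobut-2-ene
Product: 11 2-oxo-1β-methyl-1α-[(Z)-3-iodobut-2-enyl]-5β-isopropenyl-4α-(tert-butyldimethylsilyloxy)cyclopentane, via lithium enolate 10 (not isolated)
Conditions: MeLi, THF, 0 °C; then 4, HMPA, −78 to −20 °C
Reagents that add atoms: none
Why: MeLi cleavage of the silyl enol ether gives the regiodefined lithium enolate, whose SN2 alkylation by the allylic bromide occurs anti to the adjacent C5 isopropenyl group, so C10 enters α and the C1 methyl ends β (enolate alkylation creating the quaternary centre and the later trans fusion).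

Step 7
Reactants: 11 alkylated ketone
Product: 12 C2 ethylene ketal of 11
Conditions: Me3SiOCH2CH2OSiMe3, Me3SiOTf (cat.), CH2Cl2, −78 to −20 °C
Reagents that add atoms: 1,2-bis(trimethylsilyloxy)ethane, C[Si](C)(C)OCCO[Si](C)(C)C
Why: Noyori ketalisation works at low temperature on hindered ketones and spares the β-silyloxy group and both olefins.

Step 8
Reactants: 12 silyloxy ketal
Product: 13 4α-hydroxy ketal
Conditions: Bu4NF, THF, 0 °C to rt
Reagents that add atoms: none
Why: Fluoride cleavage of the secondary silyl ether leaves the ketal, the alkenyl iodide and the isopropenyl group untouched at this temperature.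

Step 9
Reactants: 13 4α-hydroxy ketal
Product: 14 4-oxo ketal
Conditions: Dess–Martin periodinane, pyridine, CH2Cl2, 0 °C to rt
Reagents that add atoms: none
Why: Buffered Dess–Martin oxidation gives the ketone without epimerising C5 or drawing the isopropenyl double bond into conjugation.

Step 10
Reactants: 14 4-oxo ketal
Product: 15 4β-hydroxy-4α-isopropyl ketal
Conditions: i-PrMgCl, anhydrous CeCl3, THF, −78 to −40 °C
Reagents that add atoms: isopropylmagnesium chloride, CC(C)[Mg]Cl
Why: 1,2-Addition of the organocerium reagent, which suppresses enolisation and β-hydride transfer, occurs anti to the adjacent C5 isopropenyl group, so the isopropyl group enters α and the C4 hydroxyl ends β.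

Step 11
Reactants: 15 tertiary alcohol
Product: 16 4β-triethylsilyl ether of 15
Conditions: Et3SiOTf, 2,6-lutidine, CH2Cl2, −78 to 0 °C
Reagents that add atoms: triethylsilyl trifluoromethanesulfonate, CC[Si](CC)(CC)OS(=O)(=O)C(F)(F)F
Why: Silylation of the hindered tertiary alcohol with the silyl triflate blocks retro-aldol cleavage and palladium alkoxide chemistry in the next two steps.

Step 12
Reactants: 16 silyl ether
Product: 18 5β-acetyl cyclisation precursor, via vicinal diol 17 (not isolated)
Conditions: OsO4 (cat.), NaIO4, 2,6-lutidine, dioxane/H2O, rt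
Reagents that add atoms: osmium tetroxide, O=[Os](=O)(=O)=O (oxygen donor, re-formed by sodium periodate, [Na+].[O-]I(=O)(=O)=O)
Why: In this lutidine-buffered Lemieux–Johnson cleavage OsO4 selects the 1,1-disubstituted isopropenyl group over the electron-poor trisubstituted iodoalkene, and periodate cleaves the diol to the methyl ketone.

Step 13
Reactants: 18 5β-acetyl cyclisation precursor
Product: 19 trans-fused 6-oxo bicycle with C8=C9 olefin (C2 ketal; 4β-OSiEt3)
Conditions: Pd(OAc)2 (10 mol%), XPhos (2-dicyclohexylphosphino-2′,4′,6′-triisopropylbiphenyl, 20 mol%), K3PO4 (3 equiv), toluene (0.01 M), 80 °C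
Reagents that add atoms: none
Why: Zerovalent palladium, formed in situ from Pd(OAc)2 and the bulky biarylphosphine, inserts into the alkenyl C8–I bond with retention of the Z geometry; phosphate deprotonates the palladium-bound methyl ketone at C7, and reductive elimination from the resulting alkenyl palladium enolate forms C7–C8. The closest known reaction type is the palladium-catalysed intramolecular α-alkenylation of ketones with alkenyl halides, together with the Buchwald–Hartwig α-arylation of ketones with K3PO4 as base. Ring B closes as a seven-membered ring, formally in a 7-(enolendo)-exo mode with respect to the departing iodide; the bond arises by reductive elimination from an eight-membered palladacycle, and the C8=C9 double bond ends inside the ring, which is possible only because iodine and C10 are cis. No stereocentre is created; the trans fusion is already fixed at C1 and C5. The step needs enolisation at the acetyl methyl (C7) only, which is secured because C5–H is tertiary and flanked by two fully substituted carbons and C2 is masked as the ketal; it also needs the C4 oxygen to stay, which the silyl ether and the weak, insoluble base secure. The β,γ-position of the new double bond should be kept by the aprotic medium and by stopping at full conversion.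

Step 14
Reactants: 19 silyloxy ketone
Product: 20 4β-hydroxy ketone
Conditions: HF·pyridine, pyridine, THF, 0 °C to rt
Reagents that add atoms: none
Why: Buffered HF·pyridine removes the tertiary silyl ether under non-basic conditions, which avoids retro-aldol cleavage and conjugation of the β,γ-enone and leaves the ketal in place.

Step 15
Reactants: 20 4β-hydroxy ketone
Product: 21 4β,6α-diol
Conditions: Me4NBH(OAc)3, MeCN/AcOH 1:1, −30 °C
Reagents that add atoms: none
Why: In this Evans–Saksena reduction the C4 hydroxyl exchanges onto boron and delivers hydride to the β face of the C6 carbonyl, giving the anti 1,3-diol with the C6 hydroxyl α.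

Step 16
Reactants: 22 4-hydroxybenzoic acid
Product: 24 4-(tert-butyldimethylsilyloxy)benzoic acid, via bis-silylated benzoate 23 (not isolated)
Conditions: t-BuMe2SiCl, imidazole, DMF, rt; then K2CO3, THF/MeOH/H2O, rt; acidic work-up
Reagents that add atoms: tert-butyldimethylsilyl chloride, CC(C)(C)[Si](C)(C)Cl
Why: Exhaustive silylation followed by selective hydrolysis of the labile silyl ester leaves the aryl silyl ether, a standard way to mask the phenol of a hydroxybenzoic acid.

Step 17
Reactants: 21 4β,6α-diol; 24 4-(tert-butyldimethylsilyloxy)benzoic acid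
Product: 25 6α-[4-(tert-butyldimethylsilyloxy)benzoate] of 21
Conditions: DCC, DMAP, CH2Cl2, 0 °C to rt
Reagents that add atoms: none
Why: Steglich esterification acylates the secondary C6 hydroxyl, while the hindered tertiary C4 hydroxyl does not react.

Step 18
Reactants: 25 ketal ester
Product: 26 2-oxo ester
Conditions: PPTS, acetone/H2O, 50 °C
Reagents that add atoms: water, O
Why: Mild acid-catalysed ketal hydrolysis frees the C2 ketone; the benzoate, the aryl silyl ether and the tertiary alcohol tolerate PPTS.

Step 19
Reactants: 26 2-oxo ester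
Product: 27 2α-hydroxy ester
Conditions: Me4NBH(OAc)3, MeCN/AcOH 1:1, −20 to 0 °C
Reagents that add atoms: none
Why: In this second Evans–Saksena reduction the β-oriented C4 hydroxyl delivers hydride across ring A to the β face of the C2 carbonyl, giving the trans 1,3-diol with the C2 hydroxyl α.

Step 20
Reactants: 27 2α-hydroxy ester
Product: 28 2α-acetate
Conditions: Ac2O, pyridine, DMAP (cat.), CH2Cl2, 0 °C to rt
Reagents that add atoms: acetic anhydride, CC(=O)OC(C)=O
Why: DMAP-catalysed acetylation esterifies the secondary C2 hydroxyl; the tertiary C4 hydroxyl is too hindered to react under these conditions.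

Step 21
Reactants: 28 2α-acetate
Product: 29 target CNP0275279.1
Conditions: Bu4NF, AcOH, THF, 0 °C
Reagents that add atoms: none
Why: Fluoride cleaves the aryl silyl ether quickly, and the acetic acid buffer keeps the medium non-basic so that the acetate and the benzoate stay in place (silyl ether cleavage).

**Compound list**

1 | but-2-yn-1-ol | CC#CCO | starting material
2 | cyclic alkenylalanate from 1 (sodium salt; Al bound to C3 and to oxygen, two 2-methoxyethoxy groups on Al; not isolated) | CC1=CCO[Al-]1(OCCOC)OCCOC.[Na+] | intermediate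
3 | (Z)-3-iodobut-2-en-1-ol | OC/C=C(\I)C | intermediate
4 | (Z)-1-bromo-3-iodobut-2-ene | BrC/C=C(\I)C | intermediate
5 | (R)-4-(tert-butyldimethylsilyloxy)cyclopent-2-en-1-one | O=C1C=C[C@H](O[Si](C)(C)C(C)(C)C)C1 | starting material
6 | (R)-4-(tert-butyldimethylsilyloxy)-2-iodocyclopent-2-en-1-one | O=C1C(I)=C[C@H](O[Si](C)(C)C(C)(C)C)C1 | intermediate
7 | (R)-4-(tert-butyldimethylsilyloxy)-2-methylcyclopent-2-en-1-one | O=C1C(C)=C[C@H](O[Si](C)(C)C(C)(C)C)C1 | intermediate
8 | isopropenylmagnesium bromide | CC(=C)[Mg]Br | starting material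
9 | silyl enol ether: 2-(trimethylsilyloxy)-1-methyl-5β-isopropenyl-4α-(tert-butyldimethylsilyloxy)cyclopent-1-ene | C[Si](C)(C)OC1=C(C)[C@@H](C(C)=C)[C@H](O[Si](C)(C)C(C)(C)C)C1 | intermediate
10 | lithium enolate corresponding to 9 (not isolated) | [Li]OC1=C(C)[C@@H](C(C)=C)[C@H](O[Si](C)(C)C(C)(C)C)C1 | intermediate
11 | 2-oxo-1β-methyl-1α-[(Z)-3-iodobut-2-enyl]-5β-isopropenyl-4α-(tert-butyldimethylsilyloxy)cyclopentane | O=C1C[C@@H](O[Si](C)(C)C(C)(C)C)[C@H](C(C)=C)[C@@]1(C)C/C=C(\I)C | intermediate
12 | C2 ethylene ketal of 11 | O1CCOC12C[C@@H](O[Si](C)(C)C(C)(C)C)[C@H](C(C)=C)[C@@]2(C)C/C=C(\I)C | intermediate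
13 | 4α-hydroxy ketal | O1CCOC12C[C@@H](O)[C@H](C(C)=C)[C@@]2(C)C/C=C(\I)C | intermediate
14 | 4-oxo ketal | O1CCOC12CC(=O)[C@H](C(C)=C)[C@@]2(C)C/C=C(\I)C | intermediate
15 | 4β-hydroxy-4α-isopropyl ketal | O1CCOC12C[C@@](O)(C(C)C)[C@H](C(C)=C)[C@@]2(C)C/C=C(\I)C | intermediate
16 | 4β-triethylsilyl ether of 15 | O1CCOC12C[C@@](O[Si](CC)(CC)CC)(C(C)C)[C@H](C(C)=C)[C@@]2(C)C/C=C(\I)C | intermediate
17 | vicinal diol from the isopropenyl group of 16 (mixture at the new carbinol carbon; not isolated) | O1CCOC12C[C@@](O[Si](CC)(CC)CC)(C(C)C)[C@H](C(C)(O)CO)[C@@]2(C)C/C=C(\I)C | intermediate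
18 | cyclisation precursor: 5β-acetyl, 1α-[(Z)-3-iodobut-2-enyl], 1β-methyl, 4β-OSiEt3, 4α-isopropyl, C2 ethylene ketal | O1CCOC12C[C@@](O[Si](CC)(CC)CC)(C(C)C)[C@H](C(C)=O)[C@@]2(C)C/C=C(\I)C | intermediate
19 | trans-fused β,γ-unsaturated cycloheptenone: 6-oxo, C8=C9, 8-methyl, 4β-OSiEt3, C2 ethylene ketal | O1CCOC12C[C@@](O[Si](CC)(CC)CC)(C(C)C)[C@@H]3C(=O)CC(C)=CC[C@@]23C | intermediate
20 | 4β-hydroxy-6-oxo bicycle (C2 ketal) | O1CCOC12C[C@@](O)(C(C)C)[C@@H]3C(=O)CC(C)=CC[C@@]23C | intermediate
21 | 4β,6α-diol (C2 ketal) | O1CCOC12C[C@@](O)(C(C)C)[C@@H]3[C@@H](O)CC(C)=CC[C@@]23C | intermediate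
22 | 4-hydroxybenzoic acid | OC(=O)c1ccc(O)cc1 | starting material
23 | tert-butyldimethylsilyl 4-(tert-butyldimethylsilyloxy)benzoate (not isolated) | CC(C)(C)[Si](C)(C)OC(=O)c1ccc(O[Si](C)(C)C(C)(C)C)cc1 | intermediate
24 | 4-(tert-butyldimethylsilyloxy)benzoic acid | OC(=O)c1ccc(O[Si](C)(C)C(C)(C)C)cc1 | intermediate
25 | 6α-[4-(tert-butyldimethylsilyloxy)benzoate], 4β-OH, C2 ketal | O1CCOC12C[C@@](O)(C(C)C)[C@@H]3[C@@H](OC(=O)c4ccc(O[Si](C)(C)C(C)(C)C)cc4)CC(C)=CC[C@@]23C | intermediate
26 | 2-oxo-4β-hydroxy-6α-aroyloxy bicycle | O=C1C[C@@](O)(C(C)C)[C@@H]2[C@@H](OC(=O)c3ccc(O[Si](C)(C)C(C)(C)C)cc3)CC(C)=CC[C@@]12C | intermediate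
27 | 2α,4β-dihydroxy-6α-aroyloxy bicycle | O[C@H]1C[C@@](O)(C(C)C)[C@@H]2[C@@H](OC(=O)c3ccc(O[Si](C)(C)C(C)(C)C)cc3)CC(C)=CC[C@@]12C | intermediate
28 | 2α-acetoxy-4β-hydroxy-6α-[4-(tert-butyldimethylsilyloxy)benzoyloxy] bicycle | CC(=O)O[C@H]1C[C@@](O)(C(C)C)[C@@H]2[C@@H](OC(=O)c3ccc(O[Si](C)(C)C(C)(C)C)cc3)CC(C)=CC[C@@]12C | intermediate
29 | CNP0275279.1: 2α-acetoxy-4β-hydroxy-4α-isopropyl-6α-(4-hydroxybenzoyloxy)-1β,8-dimethyl trans-fused bicyclo[5.3.0]dec-8-ene (route numbering) | CC(=O)O[C@H]1C[C@@](O)(C(C)C)[C@@H]2[C@@H](OC(=O)c3ccc(O)cc3)CC(C)=CC[C@@]12C | target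

**Step count and risks**

Total steps: 21. Longest linear sequence: 18 steps (steps 3–15 and 17–21, from 5 to 29).

Steps most likely to fail:

1. Step 13 (ring closure). Closure of the seven-membered ring through an eight-membered palladacycle may be outrun by protodeiodination, or prolonged contact with base may move the C8=C9 double bond into conjugation with the C6 carbonyl. Fallback: starting from 18, kinetic enolisation with LiN(i-Pr)2 in the presence of Me3SiCl (THF, −78 °C) gives the terminal trimethylsilyl enol ether F1. Heating F1 with PdCl2(P(o-tolyl)3)2 (cat.) and Bu3SnF in toluene forms the tin enolate in situ and couples it with the alkenyl iodide (palladium-catalysed alkenylation of silyl enol ethers through tin enolates, no Brønsted base present). This gives 19, and the route goes on with step 14.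

2. Step 6 (quaternary centre at C1). O-alkylation, proton exchange between product and enolate with loss of the C4 silanolate, or incomplete anti selectivity may interfere when the hindered tetrasubstituted enolate meets the substituted allylic bromide. Fallback: the side chain is built in two stages. Starting from 9, enolate 10 is formed as before and alkylated with the small, very reactive methyl bromoacetate (THF/HMPA, −78 °C) to give the keto ester F2. Ketalisation as in step 7 gives the ketal ester F3, and i-Bu2AlH (CH2Cl2, −78 °C) reduces it to the aldehyde F4. Stork–Zhao-type olefination of F4 with the ylide from (1-iodoethyl)triphenylphosphonium iodide and NaN(SiMe3)2 (THF, −78 °C) gives the (Z)-iodoalkene, which is 12, and the route goes on with step 8.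

3. Step 15 (C6 carbinol). Exchange of the hindered tertiary C4 hydroxyl onto boron may be slow, or hydride delivery may be hampered by the angular methyl, so that conversion or facial selectivity at C6 is poor. Fallback: steric approach control followed by inversion. Starting from 20, NaBH4 (MeOH, −40 °C) should attack anti to the angular C1 methyl and give the 6β-alcohol F5. Mitsunobu esterification of F5 with acid 24 (PPh3, DIAD, toluene, 0 °C to rt) inverts C6 and gives ester 25 directly, and the route goes on with step 18.

Further compounds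
F1 | step 13 | trimethylsilyl enol ether of 18 (CH2=C(OSiMe3) group on C5) | O1CCOC12C[C@@](O[Si](CC)(CC)CC)(C(C)C)[C@H](C(=C)O[Si](C)(C)C)[C@@]2(C)C/C=C(\I)C
F2 | step 6 | keto ester: 2-oxo-1β-methyl-1α-(methoxycarbonylmethyl)-5β-isopropenyl-4α-(tert-butyldimethylsilyloxy)cyclopentane | O=C1C[C@@H](O[Si](C)(C)C(C)(C)C)[C@H](C(C)=C)[C@@]1(C)CC(=O)OC
F3 | step 6 | C2 ethylene ketal of F2 | O1CCOC12C[C@@H](O[Si](C)(C)C(C)(C)C)[C@H](C(C)=C)[C@@]2(C)CC(=O)OC
F4 | step 6 | ketal aldehyde (1α-CH2CHO) | O1CCOC12C[C@@H](O[Si](C)(C)C(C)(C)C)[C@H](C(C)=C)[C@@]2(C)CC=O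
F5 | step 15 | 4β,6β-diol (C6 epimer of 21) | O1CCOC12C[C@@](O)(C(C)C)[C@@H]3[C@H](O)CC(C)=CC[C@@]23C
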